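**Retrosynthetic overview**
- The C2 hydroxymethyl group comes from a C2 methyl ester. The pyridone ring (N1, C2, C3, C4, C4a, C8a) is the only ring made in the route, by oxalate annulation of a β-keto O-methyl oxime (C2–C3 bond, then N1–C2 closure).
- The β-keto oxime comes from an aldol adduct in which C8a is the only ketone, so the N–OMe unit is placed on C8a without ambiguity.
- Enabling feature: in the carbocycle, C8a (N-bearing, ketone oxidation level), C4a (carrying the C4 acyl carbon) and the stereocentre C5 are the carbonyl, α- and β-carbons of a latent cyclohex-2-en-1-one. The octyl–C5 bond is therefore a conjugate-addition bond, and the enolate it leaves is the C4a nucleophile needed for the C4a–C4 bond.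
- Key disconnection: Cu-catalysed asymmetric conjugate addition of octylmagnesium bromide to cyclohex-2-enone with aldol trapping by methoxyacetaldehyde. It forms octyl–C5 and C4a–C4, sets C5, and assembles 17 of the 20 carbons.
- Ring order: carbocycle purchased as cyclohexenone; pyridone ring closed in step 4.

Key step: step 1

Remark (assumption): anhydrous methoxyacetaldehyde is treated as a commercial reagent; it can also be freshly liberated from its commercial dimethyl acetal and distilled before use.

**Step 1**
Reactants: 1 cyclohex-2-en-1-one; 2 n-octylmagnesium bromide; 3 methoxyacetaldehyde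
Product: 5 (2R,3R)-2-(1-hydroxy-2-methoxyethyl)-3-octylcyclohexan-1-one (trans; both carbinol epimers), via magnesium enolate 4 (not isolated)
Conditions: CuBr·SMe2 (5 mol%), Taniaphos-type ferrocenyl diphosphine (6 mol%, antipode giving the R product), 2 (1.15 eq, slow addition), Et2O, 0 °C; then 3 (1.5 eq), −78 °C; aq NH4Cl at −78 °C
Reagents that add atoms: n-octylmagnesium bromide, CCCCCCCC[Mg]Br; methoxyacetaldehyde, COCC=O
Why: Copper-catalysed asymmetric conjugate addition of a Grignard reagent with aldol trapping of the enolate (a three-component coupling of the Noyori type; both the Cu/ferrocenyl-diphosphine addition to cyclic enones and enolate–aldehyde trapping are established): the octylcuprate π-complex of 1 undergoes oxidative addition at the β-carbon and reductive elimination to form the octyl–C5 bond, leaving magnesium enolate 4, whose α-carbon (future C4a) adds to 3 to form C4a–C4. No ring is closed in this step. The C5 stereocentre is set by the chiral diphosphine on copper, which differentiates the faces of the flat enone (the ligand antipode that gives the R enolate is used, its sense to be checked on a protonated aliquot against the known 3-alkylcyclohexanone series); the C4a centre should form trans to octyl under substrate control and the carbinol centre is uncontrolled, but both are erased later. The step needs 1,4- over 1,2-addition, secured by copper catalysis in Et2O with slow Grignard addition, and a single enolate regioisomer, secured by the enone itself, since conjugate addition can only place the enolate between the carbonyl carbon and the α-carbon next to the new stereocentre. Trapping at −78 °C with a cold quench should suppress proton transfer to the enolisable aldehyde and retro-aldol.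

**Step 2**
Reactants: 5 (2R,3R)-2-(1-hydroxy-2-methoxyethyl)-3-octylcyclohexan-1-one; 6 O-methylhydroxylamine hydrochloride
Product: 7 (2S,3R)-2-(1-hydroxy-2-methoxyethyl)-3-octylcyclohexan-1-one O-methyl oxime (E/Z mixture; same trans geometry as 5)
Conditions: MeONH2·HCl (1.5 eq), pyridine (3 eq), MeOH, rt
Reagents that add atoms: O-methylhydroxylamine hydrochloride, CON.Cl
Why: Oxime ether formation on the only ketone present fixes the N–OMe unit on the future C8a; buffered conditions at rt should avoid retro-aldol and dehydration of the β-hydroxy ketone.

**Step 3**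
Reactants: 7 (2S,3R)-2-(1-hydroxy-2-methoxyethyl)-3-octylcyclohexan-1-one O-methyl oxime
Product: 8 2-methoxy-1-[(6R)-2-(methoxyimino)-6-octylcyclohexyl]ethan-1-one
Conditions: Dess–Martin periodinane (1.2 eq), CH2Cl2, 0 °C to rt
Reagents that add atoms: none
Why: Dess–Martin oxidation of the secondary carbinol gives the β-keto oxime ether (in equilibrium with its N-methoxy enaminone tautomer); the oxime ether is inert to the reagent, the ring carbon between C=N and C=O becomes epimerisable without consequence, and the non-enolisable C5 centre is untouched.

**Step 4**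
Reactants: 8 2-methoxy-1-[(6R)-2-(methoxyimino)-6-octylcyclohexyl]ethan-1-one; 9 dimethyl oxalate
Product: 11 methyl (5R)-1,3-dimethoxy-5-octyl-4-oxo-1,4,5,6,7,8-hexahydroquinoline-2-carboxylate, via Claisen adduct 10 (not isolated)
Conditions: NaOMe (4 eq), 9 (3 eq), MeOH, 0 to 50 °C; then AcOH, 60 °C
Reagents that add atoms: dimethyl oxalate, COC(=O)C(=O)OC
Why: Proposed new method: methoxide first removes the doubly activated C4a–H and then, reversibly, a C3–H (α to the C4 ketone, acidified by OMe); C-acylation of C3 by dimethyl oxalate (Claisen) gives 10, whose N-methoxy enamine nitrogen (tautomer of the oxime ether) adds to the new C2 ketone (6-exo-trig) and dehydration gives the aromatic 4-pyridone as an irreversible sink, whereas adducts at C8, C4a, N or O cannot aromatise and should revert by retro-Claisen under methoxide; the closest known reaction types are the oxalate annulation of N-alkyl α'-methoxy enaminones to 3-methoxy-4-pyridone-2-carboxylates and the N–C ring closure of N-hydroxy and N-amino enaminones in pyranone-to-pyridone exchange, the new element being an N-alkoxy (oxime ether) nitrogen as the cyclising nucleophile.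

**Step 5**
Reactants: 11 methyl (5R)-1,3-dimethoxy-5-octyl-4-oxo-1,4,5,6,7,8-hexahydroquinoline-2-carboxylate
Product: 12 (5R)-2-(hydroxymethyl)-1,3-dimethoxy-5-octyl-5,6,7,8-tetrahydroquinolin-4(1H)-one
Conditions: LiBH4 (2 eq), MeOH (2 eq), THF, 0 °C to rt; aq NH4Cl
Reagents that add atoms: none
Why: Chemoselective borohydride reduction of an ester α to the ring nitrogen (picolinate-type, further activated by the N–OMe and OMe neighbours); the vinylogous amide carbonyl, the N–O bond and the C5 centre should be inert to LiBH4.

**Compound list**
1 | cyclohex-2-en-1-one | O=C1C=CCCC1 | starting material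
2 | n-octylmagnesium bromide | CCCCCCCC[Mg]Br | starting material
3 | methoxyacetaldehyde | COCC=O | starting material
4 | bromomagnesium (3R)-3-octylcyclohex-1-en-1-olate | CCCCCCCC[C@@H]1CCCC(O[Mg]Br)=C1 | intermediate
5 | (2R,3R)-2-(1-hydroxy-2-methoxyethyl)-3-octylcyclohexan-1-one (trans; both carbinol epimers) | CCCCCCCC[C@@H]1CCCC(=O)[C@H]1C(O)COC | intermediate
6 | O-methylhydroxylamine hydrochloride | CON.Cl | starting material
7 | (2S,3R)-2-(1-hydroxy-2-methoxyethyl)-3-octylcyclohexan-1-one O-methyl oxime (E/Z mixture; trans as in 5) | CCCCCCCC[C@@H]1CCCC(=NOC)[C@H]1C(O)COC | intermediate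
8 | 2-methoxy-1-[(6R)-2-(methoxyimino)-6-octylcyclohexyl]ethan-1-one | CCCCCCCC[C@@H]1CCCC(=NOC)C1C(=O)COC | intermediate
9 | dimethyl oxalate | COC(=O)C(=O)OC | starting material
10 | methyl 3-methoxy-4-[(6R)-2-(methoxyimino)-6-octylcyclohexyl]-2,4-dioxobutanoate (present as its sodium enolate) | CCCCCCCC[C@@H]1CCCC(=NOC)C1C(=O)C(OC)C(=O)C(=O)OC | intermediate
11 | methyl (5R)-1,3-dimethoxy-5-octyl-4-oxo-1,4,5,6,7,8-hexahydroquinoline-2-carboxylate | CCCCCCCC[C@@H]1CCCc2c1c(=O)c(OC)c(C(=O)OC)n2OC | intermediate
12 | (5R)-2-(hydroxymethyl)-1,3-dimethoxy-5-octyl-5,6,7,8-tetrahydroquinolin-4(1H)-one | CCCCCCCC[C@@H]1CCCc2c1c(=O)c(OC)c(CO)n2OC | target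

**Step count and risks**
Total step count: 5. Longest linear sequence: 5 steps.

Steps most likely to fail:

1. Step 4 (proposed new method). The process at risk is site selectivity of the acylation (C8, C4a, N or O in place of C3) and ring closure by a weakly nucleophilic N-methoxy enamine nitrogen. The fallback uses known chemistry, sets out from 5 and comes back at 11. Compound 5 would be oxidised with Dess–Martin periodinane to the β-diketone (3R)-2-(2-methoxyacetyl)-3-octylcyclohexan-1-one F1. Claisen condensation of F1 with dimethyl oxalate (NaOMe, MeOH) and acid cyclodehydration (HCl, MeOH) should give methyl (5R)-3-methoxy-5-octyl-4-oxo-5,6,7,8-tetrahydro-4H-chromene-2-carboxylate F2, the classical route from 2-acylcycloalkanones to chromone-2-carboxylates; this Claisen could also acylate C8, so a regioisomeric chromone would have to be separated here. Exchange of the ring oxygen with hydroxylamine hydrochloride in pyridine (known pyranone to 1-hydroxy-4-pyridone conversion) should give methyl (5R)-1-hydroxy-3-methoxy-5-octyl-4-oxo-1,4,5,6,7,8-hexahydroquinoline-2-carboxylate F3. O-Methylation on the N–O oxygen (MeI, K2CO3, DMF) returns to 11.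

2. Step 1 (key step). The process at risk is incomplete enantiofacial control or competing 1,2-addition with the Grignard reagent, and proton transfer from the enolisable aldehyde to the basic magnesium enolate, which would lose the regiodefined enolate. The fallback sets out from 1 and 2 and comes back at 5, separating the two bond formations and changing the metal. Compound 2 would be transmetalated with ZnCl2 and freed from magnesium halides with 1,4-dioxane to give dioctylzinc F4. Cu(OTf)2/binaphthol-phosphoramidite-catalysed conjugate addition of F4 to 1 (toluene, −30 °C), with silylation of the zinc enolate by TMSOTf, should give (R)-trimethyl[(3-octylcyclohex-1-en-1-yl)oxy]silane F5, which is isolated. A Mukaiyama aldol addition of F5 to 3 (BF3·OEt2, CH2Cl2, −78 °C) returns to 5.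

3. Step 5. The process at risk is slow or unselective hydride delivery (conjugate reduction at C2 of the pyridone, or N–O cleavage on forcing). The fallback sets out from 11 and comes back at 12. Saponification (LiOH, THF/H2O) should give (5R)-1,3-dimethoxy-5-octyl-4-oxo-1,4,5,6,7,8-hexahydroquinoline-2-carboxylic acid F6. Activation with isobutyl chloroformate and N-methylmorpholine (THF, −15 °C) gives the isobutyl carbonic mixed anhydride F7, which is reduced in the same flask with NaBH4 (THF/H2O, −15 °C) to 12.

Further compounds
F1 | step 4 | (3R)-2-(2-methoxyacetyl)-3-octylcyclohexan-1-one | CCCCCCCC[C@@H]1CCCC(=O)C1C(=O)COC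
F2 | step 4 | methyl (5R)-3-methoxy-5-octyl-4-oxo-5,6,7,8-tetrahydro-4H-chromene-2-carboxylate | CCCCCCCC[C@@H]1CCCC2=C1C(=O)C(OC)=C(C(=O)OC)O2
F3 | step 4 | methyl (5R)-1-hydroxy-3-methoxy-5-octyl-4-oxo-1,4,5,6,7,8-hexahydroquinoline-2-carboxylate | CCCCCCCC[C@@H]1CCCc2c1c(=O)c(OC)c(C(=O)OC)n2O
F4 | step 1 | dioctylzinc | CCCCCCCC[Zn]CCCCCCCC
F5 | step 1 | (R)-trimethyl[(3-octylcyclohex-1-en-1-yl)oxy]silane | CCCCCCCC[C@@H]1CCCC(O[Si](C)(C)C)=C1
F6 | step 5 | (5R)-1,3-dimethoxy-5-octyl-4-oxo-1,4,5,6,7,8-hexahydroquinoline-2-carboxylic acid | CCCCCCCC[C@@H]1CCCc2c1c(=O)c(OC)c(C(=O)O)n2OC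
F7 | step 5 | (5R)-1,3-dimethoxy-5-octyl-4-oxo-1,4,5,6,7,8-hexahydroquinoline-2-carboxylic isobutyl carbonic anhydride | CCCCCCCC[C@@H]1CCCc2c1c(=O)c(OC)c(C(=O)OC(=O)OCC(C)C)n2OC
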